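## Analysis of the target

Compound 28 is a bicyclo[3.2.1]oct-2-en-8-one. A six-membered ring (C1–C2–C3–C4–C5–C8) and a cyclopentanone (C1–C7–C6–C5–C8) share the bridgeheads C1 and C5 and the carbonyl carbon C8; these atom labels are kept for the same atoms in every precursor. The five stereocentres (1S,4S,5S,6S,7R) are contiguous. C1 (allyl) and C5 (methoxy) are fully substituted bridgeheads whose configurations are tied to each other by the bicycle. The aryl group on C6 is exo (on the C8 side) and trans to the endo methyl group on C7, and the acetoxy group on C4 points to the C8 side, anti to the C5–C6 bond. Sensitive groups are the methyl enol ether at C2=C3 (acid), the allylic acetate at C4 that is also β to the C8 ketone (ionisation, retro-aldol once deacetylated), the strained bridging ketone, the terminal alkene and the electron-rich veratryl ring; whenever C4 is a ketone, C4–C5–C8 is a non-enolisable β-diketone that nucleophilic bases cleave. The synthesis is hard because of the two quaternary bridgeheads (one oxygenated), the five adjacent stereocentres, and a C4 configuration opposite to the one hydride addition to a C4 ketone should give. The strategy rests on one feature: C1 is bonded to both C8 and C7 and, through C2–C3–C4, to C5, so it can be introduced as one tethered carbon that inserts into the C8–C7 bond of a cyclobutanone made of C8, C5, C6 and C7, whose trans aryl/methyl pair maps onto an (E)-alkene in a ketene-type [2+2] cycloaddition.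

## Retrosynthetic reasoning

**C4–O (acetate).** The C4–O bond of 28 is cut first, back to the epimeric allylic alcohol 27, with inversion. The C4 carbonyl of 26 should accept hydride from the open C8 face, which leaves the hydroxyl on the wrong side. A Mitsunobu esterification installs the acetate and corrects C4 together, and it comes last so that the β-acetoxy ketone is not carried through other steps.

**C4–H.** Alcohol 27 comes from enone 26 by 1,2-reduction. The forward step has to reduce the conjugated C4 carbonyl and leave the C8 ketone.

**C3–O.** The enol ether of 26 is the O-methyl derivative of diosphenol 25, the enol form of triketone 24. Triketone 24 arises by oxidation of α-hydroxy ketone 23, which comes from dione 21 by enolate hydroxylation. C3 is the only enolisable carbon of 21 (C8 lies between two quaternary bridgeheads), so there is no regiochemical question, and 24 can enolise only toward C2.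

**C1–C8 and C1–C7 (key).** In 21 the bonds from C1 to C8 and to C7 are cut and C7 is returned to C8. This gives diazo ketone 20, a cyclobutanone that carries C1 on a three-atom tether from C5. The cut removes both rings and the quaternary C1 in one operation and leaves a four-membered ring whose stereocentres can be set by reliable means. In the forward direction C1 must add to C8, C7 must migrate in preference to C5, and ring enlargement must outrun epoxide closure. Compound 20 cannot be stored and is released in the flask from sulfonylhydrazone 18 through its salt 19.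

**C5–C4.** Compound 18 is cut between C5 and the acyl carbon C4 into enolate 17 and acyl donor 16. Acylation makes C5 quaternary, anti to the neighbouring aryl group. A free sulfonylhydrazone N–H cannot be carried on an activated acyl group because it closes onto it; 16 is that closed form, used on purpose, so the enolate opens the ring and frees the hydrazone in the same event. Enolate 17 is generated regiospecifically from silyl enol ether 8, which is formed from ketone 7 toward the methoxy-bearing α-carbon.

**Acyl donor.** Compound 16 is opened at its N–acyl and C=N bonds to keto acid 13 and sulfonylhydrazide 14 (through 15). Keto acid 13 is cut at the ketone–allyl bond to the N-methoxy-N-methylamide 11 and allylmagnesium bromide 12, and 11 to succinic anhydride 9 and the hydroxylamine salt 10. The amide stops the addition at the ketone stage.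

**Cyclobutanone.** Ketone 7 is cut across C8–C7 and C5–C6 into keteniminium ion 5 and (E)-methylisoeugenol 4. This [2+2] places the carbonyl carbon on the methyl-bearing alkene carbon, carries the (E) geometry into the trans C6/C7 pair and, with a C2-symmetric amine, sets their absolute configuration. Ion 5 is formed from amide 3, made from acid chloride 1 and amine 2; hydrolysis of iminium salt 6 returns the auxiliary.

## Alternatives that were turned down

**Alternative 1:** Nazarov route.
- Disconnection: the C6–C7 bond of the cyclopentanone; the three-carbon bridge C2–C3–C4 is added afterwards.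
- Forward key step: a chiral Lewis acid activates the cross-conjugated dienone A2, conrotatory 4π closure forms C6–C7, and a silane delivers hydride to C5 of the methoxy-stabilised oxyallyl cation to give β-keto ester A1.
- For it: the push–pull dienone is of the kind that cyclises under mild catalysis, conrotation turns alkene geometry into the trans C6/C7 pair, absolute control is catalytic, and the reaction class is well precedented. On precedent and on catalytic induction it is stronger than step 8.
- Against it: A1 holds only the five-membered ring. Both future bridgeheads are still C–H carbons, so C1 must be allylated, C5 substituted, a three-carbon unit built and the bridge closed across the two α-positions, each at a hindered carbon and with the two arms cis. Hydride capture must also choose C5 over C1. At least eight further steps are estimated to reach the stage of 21.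
- Comparison: the chosen strategy gives up catalytic induction and precedent; in exchange one step closes the six-membered ring, makes C1 quaternary and leaves C4 already oxidised.

**Alternative 2:** masked o-quinone Diels–Alder route.
- Disconnection: C1–C7 and, once a 1,2-shift of C6 from C5 back to C4 is undone, C4–C6.
- Forward key step: dienone A4 adds the acyl oxazolidinone A5 across C1 and C4 to give bicyclo[2.2.2]octenone A3. Ionisation of the ketal and migration of C6 from C4 to the ketal carbon would then give the bicyclo[3.2.1] skeleton with oxygen at C4.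
- For it: cycloadditions of such dienones are dependable, C1 becomes quaternary in the cycloaddition, and the ring arrives with its oxygen pattern (C8 ketone, the ketal carbon that becomes C5, bromine as a handle for the C3 methoxy group). In precedent and in oxygenation it is stronger than the chosen route.
- Against it: A4 is an electron-poor, dimerisation-prone diene that pairs best with electron-rich alkenes, so the acceptor-substituted A5 is a mismatched partner. The C7 substituent enters as an acyl group that needs about three steps to become methyl. The shift must move C6 and not the vinyl carbon C3, the cation at C4 must be captured with the right configuration, and bromine must still be exchanged for methoxy at a hindered alkene.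
- Comparison: the chosen route is shorter, starts with the methyl group in place, needs no redox correction at C7 and fixes C6/C7 by a stereospecific cycloaddition.

**Alternative 3:** crossed photocycloaddition route.
- Disconnection: C1–C7 together with a sacrificial bond C2–C6 that is cleaved later.
- Forward key step: triplet-sensitised irradiation of cyclohexenone A7 joins C1=C2 to the arylpropenyl unit C6=C7 in the crossed sense and gives cage ketone A6 with a bicyclo[2.1.1]hexane core. Cleavage of the strained C2–C6 bond next to the C3 carbonyl would then release the bicyclo[3.2.1]octane.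
- For it: the hindered C1–C7 bond and the quaternary C1 form with light as the only reagent, the 1,5-relationship of the two alkenes makes the crossed regiochemistry reliable, and no migratory-aptitude question arises. On that point it is stronger than step 8.
- Against it: the arylpropene is itself a triplet acceptor, so E/Z isomerisation and stepwise biradical closure erase the alkene geometry and C7 is not secured. C6 becomes a stereocentre only in the fragmentation. A6 carries its ketone at C3 and a methylene at C4, the reverse of what 28 needs. A7 needs an enantiopure quaternary C5 made beforehand.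
- Comparison: the chosen strategy sets C6 and C7 early by a stereospecific polar cycloaddition, arrives with C4 oxidised and is shorter.

Key step: step 8

Assumption: the (2S,5S) auxiliary is taken to induce the (3S,4R) configuration of 7; if the sense of induction is the opposite, its commercial (2R,5R) antipode is used and nothing else changes.

## Route

Step 1
Reactants: 1 methoxyacetyl chloride; 2 (2S,5S)-2,5-dimethylpyrrolidine
Product: 3 1-[(2S,5S)-2,5-dimethylpyrrolidin-1-yl]-2-methoxyethan-1-one
Conditions: Et3N, CH2Cl2, 0 °C → rt
Reagents that add atoms: none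
Why: N-acylation of a secondary amine with an acid chloride; the C2-symmetric amine makes the two N–C rotamers of the later keteniminium ion identical.

Step 2
Reactants: 3 1-[(2S,5S)-2,5-dimethylpyrrolidin-1-yl]-2-methoxyethan-1-one; 4 (E)-methylisoeugenol
Product: 7 (2S,3S,4R)-3-(3,4-dimethoxyphenyl)-2-methoxy-4-methylcyclobutan-1-one, via keteniminium triflate 5 (not isolated), via cyclobutaniminium triflate 6 (not isolated)
Conditions: Tf2O, 2,4,6-collidine, CH2Cl2, −25 °C; then 4, −25 °C → rt; then aq. NaHCO3, rt
Reagents that add atoms: water, O
Why: Keteniminium [2+2] cycloaddition followed by iminium hydrolysis. The methyl-bearing alkene carbon attacks the central keteniminium carbon (C8) so that charge develops at the veratryl-stabilised C6, which closes onto C5; this fixes the 3-aryl-4-methyl regiochemistry, carries the (E) geometry into the trans C6/C7 pair, and the dimethylpyrrolidinium unit differentiates the alkene faces. C5 is epimerisable (all-trans expected) and is planarised in step 3.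

Step 3
Reactants: 7 (2S,3S,4R)-3-(3,4-dimethoxyphenyl)-2-methoxy-4-methylcyclobutan-1-one
Product: 8 {[(3S,4R)-3-(3,4-dimethoxyphenyl)-2-methoxy-4-methylcyclobut-1-en-1-yl]oxy}trimethylsilane
Conditions: Et3N, then Me3SiOTf, CH2Cl2, 0 °C → rt
Reagents that add atoms: trimethylsilyl trifluoromethanesulfonate, C[Si](C)(C)OS(=O)(=O)C(F)(F)F
Why: Soft enolisation and O-silylation under equilibrating conditions; the C5–H next to the methoxy group is the more acidic α-hydrogen and the 1,2-dioxygenated alkene the more stable enol ether, so enolisation goes to C5 and the C7 configuration is kept.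

Step 4
Reactants: 9 succinic anhydride; 10 N,O-dimethylhydroxylamine hydrochloride
Product: 11 4-[methoxy(methyl)amino]-4-oxobutanoic acid
Conditions: Et3N, CH2Cl2, 0 °C → rt; then aq. HCl
Reagents that add atoms: none
Why: Ring-opening aminolysis of a cyclic anhydride; only one acyl group reacts and the free acid remains.

Step 5
Reactants: 11 4-[methoxy(methyl)amino]-4-oxobutanoic acid; 12 allylmagnesium bromide
Product: 13 4-oxohept-6-enoic acid
Conditions: 12 (2.3 equiv), THF, −78 → −20 °C; then cold 1 M HCl
Reagents that add atoms: none
Why: Ketone synthesis from an N-methoxy-N-methylamide: the first equivalent of 12 deprotonates the acid, the second adds once, and the magnesium chelate survives until the quench, which is kept cold and brief so the β,γ-double bond does not move into conjugation.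

Step 6
Reactants: 13 4-oxohept-6-enoic acid; 14 4-methylbenzenesulfonohydrazide
Product: 16 2-(4-methylbenzenesulfonyl)-6-(prop-2-en-1-yl)-4,5-dihydropyridazin-3(2H)-one, via sulfonylhydrazone acid 15 (not isolated)
Conditions: THF, rt; then EDC·HCl, CH2Cl2, 0 °C → rt
Reagents that add atoms: none
Why: Hydrazone condensation, then carbodiimide-mediated intramolecular N-acylation of the sulfonylhydrazone N–H (six-membered ring; the E/Z isomers of 15 equilibrate under the acidic conditions). The product is an N-acylsulfonamide-type acyl donor in which the acidic N–H is masked.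

Step 7
Reactants: 8 {[(3S,4R)-3-(3,4-dimethoxyphenyl)-2-methoxy-4-methylcyclobut-1-en-1-yl]oxy}trimethylsilane; 16 2-(4-methylbenzenesulfonyl)-6-(prop-2-en-1-yl)-4,5-dihydropyridazin-3(2H)-one
Product: 18 (2S,3S,4R)-3-(3,4-dimethoxyphenyl)-2-methoxy-4-methyl-2-{4-[2-(4-methylbenzenesulfonyl)hydrazinylidene]hept-6-enoyl}cyclobutan-1-one, via lithium enolate 17 (not isolated)
Conditions: MeLi, THF, 0 °C → rt; then 16, −78 → −40 °C; then aq. NH4Cl
Reagents that add atoms: none
Why: Regiospecific lithium enolate generation from a silyl enol ether, then C-acylation by ring-opening of an N-sulfonyl-activated cyclic amide; the sulfonylhydrazone anion is the leaving group, so the diazo precursor is in place when the C5–C4 bond forms. The electrophile adds to C5 anti to the adjacent C6 aryl group, which sets the quaternary centre (methoxy cis to aryl).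

Step 8
Reactants: 18 (2S,3S,4R)-3-(3,4-dimethoxyphenyl)-2-methoxy-4-methyl-2-{4-[2-(4-methylbenzenesulfonyl)hydrazinylidene]hept-6-enoyl}cyclobutan-1-one
Product: 21 (1S,5S,6S,7R)-6-(3,4-dimethoxyphenyl)-5-methoxy-7-methyl-1-(prop-2-en-1-yl)bicyclo[3.2.1]octane-4,8-dione, via sodium sulfonylhydrazonide 19 (not isolated), via diazo ketone 20 (not isolated)
Conditions: NaH, THF, 0 °C; then 1,4-dioxane, 90 °C, 0.01 M
Reagents that add atoms: none
Why: Proposed new method: NaH removes the sulfonylhydrazone N–H and salt 19 loses sulfinate on heating (aprotic Bamford–Stevens conditions), releasing the dialkyl diazo compound 20 at low stationary concentration; its nucleophilic carbon C1 adds to the strained cyclobutanone carbonyl C8 through a chair-like transition state (6-exo-trig closure of ring C1–C2–C3–C4–C5–C8; attack at C4 would need a four-membered ring), and the diazonium alkoxide expels N2 while the C8–C7 bond shifts to C1. This 1,2-shift is a ring enlargement and not a cyclisation: it turns the four-membered ring into the cyclopentanone C1–C7–C6–C5–C8 and regenerates the C8 carbonyl. The closest known reactions are the one-carbon expansion of cyclobutanones to cyclopentanones by diazoalkanes (Tiffeneau–Demjanov type) and intramolecular diazo–ketone homologations; a tethered version that leaves a bridged bicycle from a hydrazone-derived dialkyl diazo carbon is not documented. C1 is the only new stereocentre and becomes a bridgehead: it must reach the C8 face that carries the C5 acyl arm and is inverted as C7 arrives anti to the departing N2, so only the (1S) bicycle can form, while C7 migrates with retention and C5 and C6 are untouched. The step needs migration of C7 and not of C5 (which would give a fused bicyclo[3.3.0]octanedione): in the favoured chair the larger allyl group on C1 is equatorial and N2 axial, anti-periplanar to the axial C8–C7 bond, whereas C5 migration needs N2 equatorial, and C5 is fully substituted and carries the electron-withdrawing acyl group, the situation in which cyclobutanone expansions move the other α-carbon. Epoxide closure needs the alkoxide anti to N2, which the same chair does not provide, and relief of four-ring strain favours the shift. No Lewis acid is used because 18–20 are donor–acceptor cyclobutanes; high dilution suppresses azine formation, and cycloaddition of the diazo group to the allyl double bond and 1,2-hydrogen shift of the derived carbene remain the competing unimolecular paths.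

Step 9
Reactants: 21 (1S,5S,6S,7R)-6-(3,4-dimethoxyphenyl)-5-methoxy-7-methyl-1-(prop-2-en-1-yl)bicyclo[3.2.1]octane-4,8-dione
Product: 23 (1R,3S,5R,6S,7R)-6-(3,4-dimethoxyphenyl)-3-hydroxy-5-methoxy-7-methyl-1-(prop-2-en-1-yl)bicyclo[3.2.1]octane-4,8-dione, via potassium enolate 22 (not isolated)
Conditions: KN(SiMe3)2, THF, −78 °C; then 3-phenyl-2-(phenylsulfonyl)oxaziridine, −78 °C; then aq. NH4Cl
Reagents that add atoms: 3-phenyl-2-(phenylsulfonyl)oxaziridine, O=S(=O)(c1ccccc1)N1OC1c1ccccc1
Why: Enolate hydroxylation with an N-sulfonyloxaziridine; C3 is the only enolisable carbon because C8 lies between two quaternary bridgeheads, and the non-nucleophilic amide base spares the β-diketone. Oxygen should enter from the open C8 face (the other face of C3 is covered by the endo methyl group on C7); this centre is removed in step 10.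

Step 10
Reactants: 23 (1R,3S,5R,6S,7R)-6-(3,4-dimethoxyphenyl)-3-hydroxy-5-methoxy-7-methyl-1-(prop-2-en-1-yl)bicyclo[3.2.1]octane-4,8-dione
Product: 25 (1S,5R,6S,7R)-6-(3,4-dimethoxyphenyl)-3-hydroxy-5-methoxy-7-methyl-1-(prop-2-en-1-yl)bicyclo[3.2.1]oct-2-ene-4,8-dione, via triketone 24 (not isolated)
Conditions: Dess–Martin periodinane, CH2Cl2, 0 °C → rt
Reagents that add atoms: none
Why: Dess–Martin oxidation of the α-hydroxy ketone to the 1,2-diketone, which tautomerises to the diosphenol; enolisation is possible only toward C2 because C5 is quaternary.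

Step 11
Reactants: 25 (1S,5R,6S,7R)-6-(3,4-dimethoxyphenyl)-3-hydroxy-5-methoxy-7-methyl-1-(prop-2-en-1-yl)bicyclo[3.2.1]oct-2-ene-4,8-dione
Product: 26 (1S,5R,6S,7R)-6-(3,4-dimethoxyphenyl)-3,5-dimethoxy-7-methyl-1-(prop-2-en-1-yl)bicyclo[3.2.1]oct-2-ene-4,8-dione
Conditions: Me2SO4, K2CO3, acetone, rt
Reagents that add atoms: dimethyl sulfate, COS(=O)(=O)OC
Why: O-alkylation of the acidic diosphenol hydroxyl (Williamson type); carbonate is not nucleophilic enough to cleave the β-diketone, and C-methylation at the neopentyl-like C2 is disfavoured.

Step 12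
Reactants: 26 (1S,5R,6S,7R)-6-(3,4-dimethoxyphenyl)-3,5-dimethoxy-7-methyl-1-(prop-2-en-1-yl)bicyclo[3.2.1]oct-2-ene-4,8-dione
Product: 27 (1S,4R,5S,6S,7R)-6-(3,4-dimethoxyphenyl)-4-hydroxy-3,5-dimethoxy-7-methyl-1-(prop-2-en-1-yl)bicyclo[3.2.1]oct-2-en-8-one
Conditions: NaBH4, CeCl3·7H2O, MeOH, −78 °C
Reagents that add atoms: none
Why: Luche reduction (1,2-reduction of the enone). Hydride should add to C4 from the C8 face, anti to the C5–C6 bond and with no 1,3-diaxial group in its path, leaving the hydroxyl on the side of the C6–C7 bridge (4R); the conjugated, cerium-activated C4 carbonyl is expected to react before the C8 ketone flanked by two quaternary carbons.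

Step 13
Reactants: 27 (1S,4R,5S,6S,7R)-6-(3,4-dimethoxyphenyl)-4-hydroxy-3,5-dimethoxy-7-methyl-1-(prop-2-en-1-yl)bicyclo[3.2.1]oct-2-en-8-one
Product: 28 (1S,4S,5S,6S,7R)-6-(3,4-dimethoxyphenyl)-3,5-dimethoxy-7-methyl-8-oxo-1-(prop-2-en-1-yl)bicyclo[3.2.1]oct-2-en-4-yl acetate
Conditions: AcOH, PPh3, DIAD, THF, 0 °C → rt
Reagents that add atoms: acetic acid, CC(=O)O
Why: Mitsunobu esterification; acetate displaces the activated allylic oxygen with inversion along the same unhindered trajectory on the C8 face that hydride used in step 12, giving the (4S) acetate. No β-hydrogen is available for elimination (C5 quaternary, C3 sp2).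

## Compound list

1 | methoxyacetyl chloride | COCC(=O)Cl | starting material
2 | (2S,5S)-2,5-dimethylpyrrolidine | C[C@H]1CC[C@H](C)N1 | starting material
3 | 1-[(2S,5S)-2,5-dimethylpyrrolidin-1-yl]-2-methoxyethan-1-one | COCC(=O)N1[C@@H](C)CC[C@@H]1C | intermediate
4 | (E)-methylisoeugenol, 1,2-dimethoxy-4-[(1E)-prop-1-en-1-yl]benzene | C/C=C/c1ccc(OC)c(OC)c1 | starting material
5 | (2S,5S)-1-(2-methoxyethenylidene)-2,5-dimethylpyrrolidin-1-ium triflate (keteniminium triflate) | COC=C=[N+]1[C@@H](C)CC[C@@H]1C.[O-]S(=O)(=O)C(F)(F)F | intermediate
6 | (2S,5S)-1-[(2S,3S,4R)-3-(3,4-dimethoxyphenyl)-2-methoxy-4-methylcyclobutylidene]-2,5-dimethylpyrrolidin-1-ium triflate (cyclobutaniminium triflate) | CO[C@@H]1C(=[N+]2[C@@H](C)CC[C@@H]2C)[C@H](C)[C@H]1c1ccc(OC)c(OC)c1.[O-]S(=O)(=O)C(F)(F)F | intermediate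
7 | (2S,3S,4R)-3-(3,4-dimethoxyphenyl)-2-methoxy-4-methylcyclobutan-1-one | CO[C@@H]1C(=O)[C@H](C)[C@H]1c1ccc(OC)c(OC)c1 | intermediate
8 | {[(3S,4R)-3-(3,4-dimethoxyphenyl)-2-methoxy-4-methylcyclobut-1-en-1-yl]oxy}trimethylsilane | COC1=C(O[Si](C)(C)C)[C@H](C)[C@H]1c1ccc(OC)c(OC)c1 | intermediate
9 | succinic anhydride | O=C1CCC(=O)O1 | starting material
10 | N,O-dimethylhydroxylamine hydrochloride | Cl.CNOC | starting material
11 | 4-[methoxy(methyl)amino]-4-oxobutanoic acid | CON(C)C(=O)CCC(=O)O | intermediate
12 | allylmagnesium bromide (solution in Et2O) | C=CC[Mg]Br | starting material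
13 | 4-oxohept-6-enoic acid | C=CCC(=O)CCC(=O)O | intermediate
14 | 4-methylbenzenesulfonohydrazide | Cc1ccc(cc1)S(=O)(=O)NN | starting material
15 | 4-[2-(4-methylbenzenesulfonyl)hydrazinylidene]hept-6-enoic acid (E/Z mixture) | C=CCC(=NNS(=O)(=O)c1ccc(C)cc1)CCC(=O)O | intermediate
16 | 2-(4-methylbenzenesulfonyl)-6-(prop-2-en-1-yl)-4,5-dihydropyridazin-3(2H)-one | C=CCC1=NN(S(=O)(=O)c2ccc(C)cc2)C(=O)CC1 | intermediate
17 | lithium (3S,4R)-3-(3,4-dimethoxyphenyl)-2-methoxy-4-methylcyclobut-1-en-1-olate | COC1=C([O-])[C@H](C)[C@H]1c1ccc(OC)c(OC)c1.[Li+] | intermediate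
18 | (2S,3S,4R)-3-(3,4-dimethoxyphenyl)-2-methoxy-4-methyl-2-{4-[2-(4-methylbenzenesulfonyl)hydrazinylidene]hept-6-enoyl}cyclobutan-1-one (hydrazone E/Z mixture) | C=CCC(=NNS(=O)(=O)c1ccc(C)cc1)CCC(=O)[C@]1(OC)C(=O)[C@H](C)[C@H]1c1ccc(OC)c(OC)c1 | intermediate
19 | sodium salt of 18 (N-sodio sulfonylhydrazone) | C=CCC(=N[N-]S(=O)(=O)c1ccc(C)cc1)CCC(=O)[C@]1(OC)C(=O)[C@H](C)[C@H]1c1ccc(OC)c(OC)c1.[Na+] | intermediate
20 | (2S,3S,4R)-2-(4-diazohept-6-enoyl)-3-(3,4-dimethoxyphenyl)-2-methoxy-4-methylcyclobutan-1-one | C=CCC(=[N+]=[N-])CCC(=O)[C@]1(OC)C(=O)[C@H](C)[C@H]1c1ccc(OC)c(OC)c1 | intermediate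
21 | (1S,5S,6S,7R)-6-(3,4-dimethoxyphenyl)-5-methoxy-7-methyl-1-(prop-2-en-1-yl)bicyclo[3.2.1]octane-4,8-dione | C=CC[C@]12CCC(=O)[C@](OC)(C1=O)[C@H](c1ccc(OC)c(OC)c1)[C@H]2C | intermediate
22 | potassium C3=C4 enolate of 21 | C=CC[C@]12CC=C([O-])[C@](OC)(C1=O)[C@H](c1ccc(OC)c(OC)c1)[C@H]2C.[K+] | intermediate
23 | (1R,3S,5R,6S,7R)-6-(3,4-dimethoxyphenyl)-3-hydroxy-5-methoxy-7-methyl-1-(prop-2-en-1-yl)bicyclo[3.2.1]octane-4,8-dione (hydroxyl on the C8 side) | C=CC[C@]12C[C@H](O)C(=O)[C@](OC)(C1=O)[C@H](c1ccc(OC)c(OC)c1)[C@H]2C | intermediate
24 | (1R,5R,6S,7R)-6-(3,4-dimethoxyphenyl)-5-methoxy-7-methyl-1-(prop-2-en-1-yl)bicyclo[3.2.1]octane-3,4,8-trione | C=CC[C@]12CC(=O)C(=O)[C@](OC)(C1=O)[C@H](c1ccc(OC)c(OC)c1)[C@H]2C | intermediate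
25 | (1S,5R,6S,7R)-6-(3,4-dimethoxyphenyl)-3-hydroxy-5-methoxy-7-methyl-1-(prop-2-en-1-yl)bicyclo[3.2.1]oct-2-ene-4,8-dione | C=CC[C@]12C=C(O)C(=O)[C@](OC)(C1=O)[C@H](c1ccc(OC)c(OC)c1)[C@H]2C | intermediate
26 | (1S,5R,6S,7R)-6-(3,4-dimethoxyphenyl)-3,5-dimethoxy-7-methyl-1-(prop-2-en-1-yl)bicyclo[3.2.1]oct-2-ene-4,8-dione | C=CC[C@]12C=C(OC)C(=O)[C@](OC)(C1=O)[C@H](c1ccc(OC)c(OC)c1)[C@H]2C | intermediate
27 | (1S,4R,5S,6S,7R)-6-(3,4-dimethoxyphenyl)-4-hydroxy-3,5-dimethoxy-7-methyl-1-(prop-2-en-1-yl)bicyclo[3.2.1]oct-2-en-8-one (hydroxyl on the side of the C6–C7 bridge) | C=CC[C@]12C=C(OC)[C@@H](O)[C@](OC)(C1=O)[C@H](c1ccc(OC)c(OC)c1)[C@H]2C | intermediate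
28 | (1S,4S,5S,6S,7R)-6-(3,4-dimethoxyphenyl)-3,5-dimethoxy-7-methyl-8-oxo-1-(prop-2-en-1-yl)bicyclo[3.2.1]oct-2-en-4-yl acetate | C=CC[C@]12C=C(OC)[C@H](OC(C)=O)[C@](OC)(C1=O)[C@H](c1ccc(OC)c(OC)c1)[C@H]2C | target

## Step count and least certain steps

Total: 13 steps. Longest linear sequence: 10 steps (steps 1–3 and 7–13; the branch through steps 4–6 and 7–13 is equally long).

**Step 8 (key step, new method).**
- Most likely failure: migration of the ring-fusion carbon C5 instead of C7, or loss of nitrogen from the diazo carbon before it reaches the carbonyl (carbene 1,2-hydrogen shift, cycloaddition to the allyl double bond). The cause is that dialkyl diazo compounds decompose at the temperature at which the salt releases them.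
- Fallback (known reactions only): the same two bonds are made stepwise by a Tiffeneau–Demjanov sequence that sets out from 8 and returns at 21. Enolate 17, generated from 8 with MeLi, is added to acrolein at −78 °C to give the allylic carbinol F1, and Dess–Martin oxidation gives the vinyl ketone F2. Michael addition of 4-nitrobut-1-ene (cat. Et3N, MeCN) is followed in the same flask by intramolecular Henry addition of the nitronate carbon C1 to C8, giving the bicyclic nitro alcohol F3; the retro-Henry equilibrium lets the C1 epimers interconvert. Reduction with Zn in AcOH gives the amino alcohol F4, and diazotisation (NaNO2, aq. AcOH, 0 °C) triggers the shift of C7 to C1 and delivers 21.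

**Step 7.**
- Most likely failure: O-acylation of the enolate, or proton transfer from the α-methylene groups of 16 to the hindered tetrasubstituted enolate, because C–C bond formation creates a quaternary centre.
- Fallback: aldol addition followed by oxidation, setting out from 16 and 8 and returning at 18. Reduction of 16 with LiBHEt3 (THF, −78 °C) gives the cyclic N-sulfonyl hemiaminal F5, the ring tautomer of the hydrazono aldehyde. Deprotonation with LiN(SiMe3)2 opens it to the aldehyde, which is added to enolate 17 at −78 °C to give the aldol adduct F6. Brief oxidation with Dess–Martin periodinane gives 18.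

**Step 3.**
- Most likely failure: incomplete regiocontrol, with enolisation also toward C7, because both α-carbons are tertiary and the preference rests only on the acidifying effect of the methoxy group.
- Fallback: chelation-controlled soft enolisation, setting out from 7 and returning at 18. Ketone 7 is treated with MgBr2·OEt2 and i-Pr2NEt in CH2Cl2 in the presence of 16; magnesium bridges the C8 carbonyl and the C5 methoxy oxygen, so only C5–H is acidified, and the magnesium enolate is acylated in the flask. No silyl enol ether and no new compound are involved.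

**Step 2.**
- Most likely failure: poor facial selectivity, because the auxiliary is remote from C6/C7 and the (E)-alkene is acyclic, together with acid-initiated oligomerisation of the electron-rich styrene.
- Fallback: racemic synthesis and resolution, setting out from 1 and 4 and returning at 7. Acid chloride 1 and pyrrolidine give the achiral amide F7, which under the conditions of step 2 gives the racemic cyclobutanone F8. Preparative chromatography on a chiral stationary phase delivers 7, at the cost of half the material.

**Step 13.**
- Most likely failure: attack of acetate at C2 with allylic transposition, or no displacement at all, because C4 is flanked by the quaternary C5.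
- Fallback: reagent control in place of inversion, setting out from 26 and returning at 28. Enone 26 is reduced with catecholborane and 1-methyl-3,3-diphenyltetrahydro-1H,3H-pyrrolo[1,2-c][1,3,2]oxazaborole (CBS reduction), using the catalyst antipode that delivers hydride to the face of the C6–C7 bridge (both antipodes are commercial, so the matched one is found in one comparison). This gives the (4S) alcohol F9, which is acetylated (Ac2O, pyridine, cat. 4-dimethylaminopyridine) to 28.

**Step 12.**
- Most likely failure: concurrent reduction of the strained C8 ketone.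
- Fallback: exhaustive reduction and late re-oxidation, setting out from 26 and returning at 28. Excess NaBH4 in MeOH at 0 °C reduces both carbonyl groups to the diol F10. The Mitsunobu conditions of step 13 esterify only the allylic C4 hydroxyl, since the C8 hydroxyl between two quaternary carbons cannot be displaced, giving the hydroxy acetate F11. Dess–Martin oxidation of the C8 hydroxyl then gives 28.

## Further compounds

F1 | step 8 | (2S,3S,4R)-3-(3,4-dimethoxyphenyl)-2-(1-hydroxyprop-2-en-1-yl)-2-methoxy-4-methylcyclobutan-1-one (carbinol epimers) | C=CC(O)[C@]1(OC)C(=O)[C@H](C)[C@H]1c1ccc(OC)c(OC)c1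
F2 | step 8 | (2S,3S,4R)-3-(3,4-dimethoxyphenyl)-2-methoxy-4-methyl-2-(prop-2-enoyl)cyclobutan-1-one | C=CC(=O)[C@]1(OC)C(=O)[C@H](C)[C@H]1c1ccc(OC)c(OC)c1
F3 | step 8 | 8-(3,4-dimethoxyphenyl)-6-hydroxy-1-methoxy-7-methyl-5-nitro-5-(prop-2-en-1-yl)bicyclo[4.2.0]octan-2-one (cyclobutane carbons as in 18, cis ring fusion, epimers at the nitro carbon) | O[C@@]12[C@H](C)[C@@H](c3ccc(OC)c(OC)c3)[C@]1(OC)C(=O)CCC2(CC=C)[N+](=O)[O-]
F4 | step 8 | 5-amino-8-(3,4-dimethoxyphenyl)-6-hydroxy-1-methoxy-7-methyl-5-(prop-2-en-1-yl)bicyclo[4.2.0]octan-2-one (configuration as F3) | O[C@@]12[C@H](C)[C@@H](c3ccc(OC)c(OC)c3)[C@]1(OC)C(=O)CCC2(CC=C)N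
F5 | step 7 | 1-(4-methylbenzenesulfonyl)-3-(prop-2-en-1-yl)-1,4,5,6-tetrahydropyridazin-6-ol (racemic) | C=CCC1=NN(S(=O)(=O)c2ccc(C)cc2)C(O)CC1
F6 | step 7 | (2S,3S,4R)-3-(3,4-dimethoxyphenyl)-2-{1-hydroxy-4-[2-(4-methylbenzenesulfonyl)hydrazinylidene]hept-6-en-1-yl}-2-methoxy-4-methylcyclobutan-1-one (carbinol epimers) | C=CCC(=NNS(=O)(=O)c1ccc(C)cc1)CCC(O)[C@]1(OC)C(=O)[C@H](C)[C@H]1c1ccc(OC)c(OC)c1
F0 | step 3 | none | none
F7 | step 2 | 2-methoxy-1-(pyrrolidin-1-yl)ethan-1-one | COCC(=O)N1CCCC1
F8 | step 2 | racemic 3-(3,4-dimethoxyphenyl)-2-methoxy-4-methylcyclobutan-1-one (7 and its enantiomer, 1:1) | CO[C@@H]1C(=O)[C@H](C)[C@H]1c1ccc(OC)c(OC)c1.CO[C@H]1C(=O)[C@@H](C)[C@@H]1c1ccc(OC)c(OC)c1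
F9 | step 13 | (1S,4S,5S,6S,7R)-6-(3,4-dimethoxyphenyl)-4-hydroxy-3,5-dimethoxy-7-methyl-1-(prop-2-en-1-yl)bicyclo[3.2.1]oct-2-en-8-one (hydroxyl on the C8 side) | C=CC[C@]12C=C(OC)[C@H](O)[C@](OC)(C1=O)[C@H](c1ccc(OC)c(OC)c1)[C@H]2C
F10 | step 12 | C4,C8-diol from 26 (C4 as in 27; C8 hydroxyl syn to the C6–C7 bridge) | C=CC[C@]12C=C(OC)[C@@H](O)[C@](OC)([C@H]1O)[C@H](c1ccc(OC)c(OC)c1)[C@H]2C
F11 | step 12 | C4 acetate of the C8 alcohol (C4 as in 28; C8 hydroxyl syn to the C6–C7 bridge) | C=CC[C@]12C=C(OC)[C@H](OC(C)=O)[C@](OC)([C@H]1O)[C@H](c1ccc(OC)c(OC)c1)[C@H]2C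
A1 | alternative 1 | methyl 4-(3,4-dimethoxyphenyl)-3-methoxy-5-methyl-2-oxocyclopentane-1-carboxylate | COC(=O)[C@@H]1C(=O)[C@@H](OC)[C@H](c2ccc(OC)c(OC)c2)[C@H]1C
A2 | alternative 1 | methyl (2Z)-2-[(2Z)-3-(3,4-dimethoxyphenyl)-2-methoxyprop-2-enoyl]but-2-enoate | COc1ccc(/C=C(OC)/C(=O)/C(C(=O)OC)=C/C)cc1OC
A3 | alternative 2 | bicyclo[2.2.2]oct-5-en-2-one Diels–Alder adduct of A4 and A5 | C=CC[C@]12C=C(Br)[C@H](C(OC)(OC)C1=O)[C@H](c1ccc(OC)c(OC)c1)[C@H]2C(=O)N1[C@@H](Cc2ccccc2)COC1=O
A4 | alternative 2 | 4-bromo-6,6-dimethoxy-2-(prop-2-en-1-yl)cyclohexa-2,4-dien-1-one | C=CCC1=CC(Br)=CC(OC)(OC)C1=O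
A5 | alternative 2 | (4S)-4-benzyl-3-[(2E)-3-(3,4-dimethoxyphenyl)prop-2-enoyl]-1,3-oxazolidin-2-one | COc1ccc(/C=C/C(=O)N2[C@@H](Cc3ccccc3)COC2=O)cc1OC
A6 | alternative 3 | crossed photoadduct, tricyclic cage ketone with a bicyclo[2.1.1]hexane core | C=CC[C@]12[C@@H]3C(=O)C[C@](OC)(C1(OC)OC)[C@]3(c1ccc(OC)c(OC)c1)[C@H]2C
A7 | alternative 3 | (5R)-5-[(1E)-1-(3,4-dimethoxyphenyl)prop-1-en-1-yl]-4,4,5-trimethoxy-3-(prop-2-en-1-yl)cyclohex-2-en-1-one | C=CCC1=CC(=O)C[C@](OC)(C1(OC)OC)/C(=C/C)c1ccc(OC)c(OC)c1
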